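## The problem

(6E)-Neomanoalide (29) is an open-chain sesterterpenoid. Numbering runs from the lactone carbonyl (C1) through C2, C3 (bearing the hydroxymethyl carbon C25) and the ring CH–O (C4), then along the chain: C5 methylene, the C6=C7 alkene (C7 bearing the hydroxymethyl carbon C24), C8, C9, the C10=C11 alkene (methyl on C11), C12, C13 and the 2,6,6-trimethylcyclohexenyl ring (C14–C19). The only stereocentre is C4 (R), the γ-carbon of the butenolide. With no second centre to relay from, it has to be set by a reagent or auxiliary. Its hydrogen becomes base-labile once the butenolide exists, so the ring should be closed late and under neutral conditions. The harder stereochemical questions are the two trisubstituted alkenes. 10E is ordinary isoprenoid geometry, but 6E is not, because the two carbon substituents on C7 (C24 and C8) are both CH2 groups and an olefination has little to tell them apart. Three electron-rich alkenes exclude ozone, peracids, hydrogenation and strong protic acid; the two primary allylic alcohols, the C5 methylene between C4 and C6, and the Michael-accepting lactone add further limits. The feature that opens the route is that C7 carries two one-carbon arms, C24 and C8, which differ only in lying trans or cis to C5 across C6=C7. With the chain cut at C8–C9 and C5 held as a protected CH2O group, this unit is the 2-alkylidene-propane-1,3-diol 6. Its two hydroxymethyl groups are constitutionally identical, so fixing 6E becomes a matter of telling two alcohols apart.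

## Retrosynthesis

**Butenolide (O–C1 and C2=C3).** Target 29 follows from bis-silyl ether 28 by desilylation. Cutting the lactone O–C1 bond and the C2=C3 bond of 28 leaves α-hydroxy ketone 26 and a two-carbon ketene ylide. An intermolecular olefination of the C3 ketone followed by lactonisation was rejected, because the ester would settle cis to the unsubstituted C25 side and close through the wrong oxygen. In the chosen closure the ester is tethered to O4 before the Wittig step, so the regiochemistry is decided by which hydroxyl is free. The forward reaction must be neutral enough to leave the C4 hydrogen untouched. Compound 26 is the primary-selective silylation product of diol 25.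

**C4–C5.** Diol 25 is the deprotected form of dioxanone 24, which is the hydrolysis product of hydrazone 23. Cutting C4–C5 in 23 gives allylic bromide 20 and hydrazone 22, made from ketone 1 and auxiliary 21. This cut brings in C3, C4 and C25 with all three oxygens as one symmetrical three-carbon piece and sets C4 under auxiliary control. The neighbouring cut at C5–C6 would need a geometry-defined vinyl metal at C6. The forward step must select one face of the azaenolate and attack C5, not C7.

**Group exchange and C8–C9.** Bromide 20 arises from alcohol 17 by silylation of the C24 hydroxyl (18), removal of the C5 4-methoxybenzyl ether (19) and bromination. In 17 the C8–C9 bond is cut. Both carbons are allylic, so the bond is made by alkylating the anion of allylic sulfone 14 with allylic bromide 9 to give 15, and the sulfonyl group is then removed reductively (through 16). A sulfone is preferred to an allyl metal because it reacts at its α-carbon and leaves C10=C11 in place. The chain is thus divided into a C9–C19 piece and a seven-carbon piece (C5–C8 plus C24). The forward steps must avoid allylic transposition, spare the acetate during coupling, and not move an alkene during desulfonylation.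

**The O–acetyl bond on C24 (key).** Bromide 9 comes from monoacetate 8, and 8 from diol 6 and acyl donor 7. No skeletal bond is cut. An olefination of a ketone flanked by two CH2O groups has no basis for selection, and chemical acylating agents hardly distinguish the arms. An enzyme pocket can read which arm lies next to the vinylic hydrogen. Diol 6 is achiral and has no geometric isomers. The forward reaction must acylate one arm only, and only once.

**Diol 6.** Diol 6 is the acetonide-free form of 5, the 4-methoxybenzyl ether of allylic alcohol 4. Alcohol 4 is the reduction product of ester 3, made by Horner–Wadsworth–Emmons olefination of 1 with 2. Ketone 1 is symmetrical, so this olefination creates no geometric isomers. The ester carbon becomes C5 and the two ring methylenes become C8 and C24.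

**Sulfone 14.** Sulfone 14 comes from bromide 13 and alcohol 12. Alcohol 12 is the reduction product of ester 11, the olefination product of ketone 10 with 2. This is the step that sets 10E, and it must deliver the E isomer in separable form.

## Roads not taken

Alternative 1: The cut is C4–C5 with the whole C5–C19 chain as electrophile. Allylic bromide A2 alkylates the lithium azaenolate of 22 to give hydrazone A1.
- **Merits:** The single stereocentre is set in the step that joins the two halves, and the alkylation has firm precedent for this hydrazone.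
- **Weak points:** As a strategy it does not say how A2 acquires the 6E geometry. A2 must be built with C24 and C8 already differentiated, which is the real difficulty. It also commits the most advanced intermediate to a very low-temperature alkylation.
- **Comparison:** For C4 this alkylation is as good as anything available, and the chosen plan uses it as step 17 (A1 differs from 23 only in the silyl group). What the chosen plan adds is an explicit, early answer to the 6E question.

Alternative 2: The cut is C7–C24, made on a chain that is complete but holds C6≡C7 as an alkyne. Homopropargylic alcohol A4, with the C4 hydroxyl in place, adds Grignard reagent A5 under iron catalysis. The alkoxide directs carbon to C7 and magnesium to C6 on the same side, and protonation gives A3 with the 6E alkene.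
- **Merits:** The geometry follows from the syn addition mechanism, not from a discrimination between like groups. In that respect this design is more secure than an enzymatic selection. C4 comes from an enantiopure precursor without an auxiliary.
- **Weak points:** Regiocontrol through a homopropargylic alkoxide with a bulky silylmethyl nucleophile is less certain than with propargylic alcohols. The later carbon–silicon oxidation needs a peroxide in the presence of three electron-rich alkenes. A3 holds C3 only as a CH2O carbon, so C25, C2 and C1 must still be attached and C3 raised to the ketone level.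
- **Comparison:** Against the mechanistic certainty the chosen plan sets a trivially accessible substrate, a position early in the route where failure is cheap, a complementary enzymatic mode in reserve, and an end game that brings C3, C4 and C25 in as one piece.

Alternative 3: No skeletal bond is cut in the key step. The achiral β,γ-unsaturated lactone A7 is isomerised by a chiral amine base that removes a proton from C2 and returns it to C4, giving A6.
- **Merits:** The stereocentre is made catalytically, without an auxiliary and without ketol intermediates, and it is made last. In step economy for C4 this is better than the chosen plan, which spends steps 16 to 21 and a stoichiometric auxiliary.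
- **Weak points:** A7 is a tetrasubstituted enol lactone with a β-substituent, beyond the simple γ-alkyl cases of this catalysis. Its C5 hydrogens lie between the enol-lactone alkene and C6=C7, so the same base can deprotonate there and move or scramble C6=C7. A shortfall in enantiopurity cannot be corrected through diastereomers. A7 still needs its own 6E-selective synthesis.
- **Comparison:** Against the better economy the chosen plan sets a predictable sense of induction, a diastereomeric intermediate (23) that can be purified, and no base near C5 once the butenolide exists.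

Key step: step 5

Assumption: the lipase is taken to acylate the hydroxymethyl arm cis to the vinylic hydrogen (trans to C5), the sense known for this enzyme class with 2-alkylidene-propane-1,3-diols; the C=N geometry of 22 and 23 and the configuration at the sulfonyl-bearing C9 of 15 and 16 are immaterial and left undefined.

## Route

Step 1
Reactants: 1 2,2-dimethyl-1,3-dioxan-5-one; 2 triethyl phosphonoacetate
Product: 3 ethyl 2-(2,2-dimethyl-1,3-dioxan-5-ylidene)acetate
Conditions: NaH, THF, 0 °C to rt
Reagents that add atoms: none
Why: Horner–Wadsworth–Emmons olefination of a symmetrical ketone, so no alkene geometry arises; the ester carbon becomes C5, the alkene carbons C6 and C7, and the ring methylenes C8 and C24.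

Step 2
Reactants: 3 ethyl 2-(2,2-dimethyl-1,3-dioxan-5-ylidene)acetate
Product: 4 2-(2,2-dimethyl-1,3-dioxan-5-ylidene)ethanol
Conditions: i-Bu2AlH (2.2 equiv), CH2Cl2, –78 to 0 °C
Reagents that add atoms: none
Why: 1,2-reduction of an α,β-unsaturated ester to the allylic alcohol by an aluminium hydride; the acetonide is inert.

Step 3
Reactants: 4 2-(2,2-dimethyl-1,3-dioxan-5-ylidene)ethanol
Product: 5 5-[2-(4-methoxybenzyloxy)ethylidene]-2,2-dimethyl-1,3-dioxane
Conditions: NaH, 4-methoxybenzyl chloride, n-Bu4NI (cat.), THF/DMF, 0 °C to rt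
Reagents that add atoms: 4-methoxybenzyl chloride, COc1ccc(CCl)cc1
Why: Williamson etherification under basic conditions that leave the acetonide intact; the 4-methoxybenzyl group marks C5 and can later be removed oxidatively in the presence of silyl ethers.

Step 4
Reactants: 5 5-[2-(4-methoxybenzyloxy)ethylidene]-2,2-dimethyl-1,3-dioxane
Product: 6 2-[2-(4-methoxybenzyloxy)ethylidene]propane-1,3-diol
Conditions: AcOH/H2O (4:1), rt
Reagents that add atoms: none
Why: Mild acid hydrolysis of the isopropylidene acetal; the benzylic ether and the allylic alcohols tolerate aqueous acetic acid.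

Step 5
Reactants: 6 2-[2-(4-methoxybenzyloxy)ethylidene]propane-1,3-diol; 7 vinyl acetate
Product: 8 (2E)-2-(hydroxymethyl)-4-(4-methoxybenzyloxy)but-2-en-1-yl acetate (acetate on the arm trans to C5)
Conditions: Burkholderia cepacia lipase (immobilised), vinyl acetate (3 equiv), t-BuOMe, rt, filtered when 6 is consumed
Reagents that add atoms: none
Why: Lipase-catalysed irreversible transesterification: the active-site serine is acetylated by vinyl acetate (the enol leaving group tautomerises to acetaldehyde, so the transfer does not reverse), and the acetyl-enzyme passes the acyl group to one primary hydroxyl of 6, forming a single O–acyl bond. The closest known reaction type is the lipase-mediated geometry-selective monoacylation of 2-alkylidene-propane-1,3-diols and, more broadly, lipase desymmetrisation of 2-substituted propane-1,3-diols. No ring closes and no stereocentre is created; what is created is a stereogenic double bond, because the two formerly equivalent arms become different. The selectivity needed is between two constitutionally identical hydroxymethyl groups and between mono- and diacylation. The substrate secures the first through the only difference between the arms: one lies cis to the vinylic hydrogen on C6, the other cis to the CH2O(4-methoxybenzyl) group, and the slimmer arm next to hydrogen should be the one admitted to the acyl-enzyme, which places the acetate trans to C5 and makes that arm C24. The second is secured because 8 has only the hindered arm left and should react much more slowly, so stopping at consumption of 6 should suffice. The aryl ether is inert to the enzyme and serves as a chromophore for monitoring.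

Step 6
Reactants: 8 (2E)-2-(hydroxymethyl)-4-(4-methoxybenzyloxy)but-2-en-1-yl acetate
Product: 9 (2Z)-2-(bromomethyl)-4-(4-methoxybenzyloxy)but-2-en-1-yl acetate
Conditions: CBr4, PPh3, CH2Cl2, –20 to 0 °C, used at once
Reagents that add atoms: carbon tetrabromide, BrC(Br)(Br)Br
Why: Appel bromination of the free C8 hydroxyl under near-neutral conditions; at low temperature direct displacement of the alkoxyphosphonium by bromide should outrun acetoxy participation and allylic transposition, so the arm assignment from step 5 is kept (the descriptor changes to Z only because CH2Br outranks CH2OAc).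

Step 7
Reactants: 10 dihydro-β-ionone; 2 triethyl phosphonoacetate
Product: 11 ethyl (2E)-3-methyl-5-(2,6,6-trimethylcyclohex-1-en-1-yl)pent-2-enoate
Conditions: NaH, THF, 0 °C to reflux; E isomer separated by chromatography
Reagents that add atoms: none
Why: Horner–Wadsworth–Emmons olefination of a methyl ketone, which should favour the E ester (ester trans to the longer chain) and so sets the 10E alkene; the minor Z ester is removed here.

Step 8
Reactants: 11 ethyl (2E)-3-methyl-5-(2,6,6-trimethylcyclohex-1-en-1-yl)pent-2-enoate
Product: 12 (2E)-3-methyl-5-(2,6,6-trimethylcyclohex-1-en-1-yl)pent-2-en-1-ol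
Conditions: i-Bu2AlH (2.2 equiv), CH2Cl2, –78 to 0 °C
Reagents that add atoms: none
Why: 1,2-reduction of the unsaturated ester to the allylic alcohol with retention of alkene geometry.

Step 9
Reactants: 12 (2E)-3-methyl-5-(2,6,6-trimethylcyclohex-1-en-1-yl)pent-2-en-1-ol
Product: 13 2-[(3E)-5-bromo-3-methylpent-3-en-1-yl]-1,3,3-trimethylcyclohex-1-ene
Conditions: PBr3, pyridine (cat.), Et2O, –10 °C; crude bromide carried on
Reagents that add atoms: phosphorus tribromide, BrP(Br)Br
Why: Standard conversion of a primary prenyl-type alcohol into the allylic bromide; cold, buffered conditions suppress allylic transposition and acid addition to the ring alkene.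

Step 10
Reactants: 13 2-[(3E)-5-bromo-3-methylpent-3-en-1-yl]-1,3,3-trimethylcyclohex-1-ene
Product: 14 {[(2E)-3-methyl-5-(2,6,6-trimethylcyclohex-1-en-1-yl)pent-2-en-1-yl]sulfonyl}benzene
Conditions: PhSO2Na, DMF, rt
Reagents that add atoms: sodium benzenesulfinate, [Na+].[O-]S(=O)c1ccccc1
Why: S-alkylation of a sulfinate by a primary allylic bromide (direct displacement), giving the allylic sulfone with the E alkene unchanged.

Step 11
Reactants: 14 {[(2E)-3-methyl-5-(2,6,6-trimethylcyclohex-1-en-1-yl)pent-2-en-1-yl]sulfonyl}benzene; 9 (2Z)-2-(bromomethyl)-4-(4-methoxybenzyloxy)but-2-en-1-yl acetate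
Product: 15 (2E,5E)-2-[2-(4-methoxybenzyloxy)ethylidene]-6-methyl-4-(phenylsulfonyl)-8-(2,6,6-trimethylcyclohex-1-en-1-yl)oct-5-en-1-yl acetate
Conditions: 14, n-BuLi, THF, –78 °C; then 9 in THF, –78 to –40 °C; AcOH quench
Reagents that add atoms: none
Why: α-Alkylation of a lithiated allylic phenyl sulfone by a primary allylic bromide, the standard sulfone coupling of polyprenoid synthesis, forms C8–C9; attack at the CH2Br of 9 is favoured over conjugate displacement at the substituted C6, and acetoxy-bearing allylic bromides are established partners at –78 °C. The sulfonyl carbon C9 becomes a racemic centre that step 12 removes.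

Step 12
Reactants: 15 (2E,5E)-2-[2-(4-methoxybenzyloxy)ethylidene]-6-methyl-4-(phenylsulfonyl)-8-(2,6,6-trimethylcyclohex-1-en-1-yl)oct-5-en-1-yl acetate
Product: 17 (2E,5E)-2-[2-(4-methoxybenzyloxy)ethylidene]-6-methyl-8-(2,6,6-trimethylcyclohex-1-en-1-yl)oct-5-en-1-ol, via hydroxy sulfone 16 (not isolated)
Conditions: LiBHEt3 (5 equiv), THF, –78 to 0 °C; then PdCl2(dppp) (5 mol %), 0 °C to rt
Reagents that add atoms: none
Why: Two known hydride reactions in one flask: LiBHEt3 first reduces the acetate to the lithium alkoxide of 16; PdCl2(dppp), reduced in situ to zerovalent palladium, then ionises the allylic sulfone, and a palladium hydride delivers hydrogen to the less substituted terminus C9 (reductive desulfonylation of allylic sulfones), leaving C10=C11 in place and E. The catalyst is added only after the acetate is gone, since an allylic acetate would itself ionise and lose the C24 oxygen, whereas the alkoxide, the aryl ether and the isolated alkenes are inert.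

Step 13
Reactants: 17 (2E,5E)-2-[2-(4-methoxybenzyloxy)ethylidene]-6-methyl-8-(2,6,6-trimethylcyclohex-1-en-1-yl)oct-5-en-1-ol
Product: 18 tert-butyl{[(2E,5E)-2-[2-(4-methoxybenzyloxy)ethylidene]-6-methyl-8-(2,6,6-trimethylcyclohex-1-en-1-yl)oct-5-en-1-yl]oxy}diphenylsilane
Conditions: t-BuPh2SiCl, imidazole, DMF, rt
Reagents that add atoms: tert-butyldiphenylsilyl chloride, CC(C)(C)[Si](Cl)(c1ccccc1)c1ccccc1
Why: Silylation of the primary C24 alcohol; the tert-butyldiphenylsilyl ether is chosen because it must survive the oxidant of step 14, the organolithium chemistry of step 17 and the aqueous acids of steps 18 and 19.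

Step 14
Reactants: 18 tert-butyl{[(2E,5E)-2-[2-(4-methoxybenzyloxy)ethylidene]-6-methyl-8-(2,6,6-trimethylcyclohex-1-en-1-yl)oct-5-en-1-yl]oxy}diphenylsilane
Product: 19 (2E,6E)-3-[(tert-butyldiphenylsilyloxy)methyl]-7-methyl-9-(2,6,6-trimethylcyclohex-1-en-1-yl)nona-2,6-dien-1-ol
Conditions: DDQ (1.2 equiv), CH2Cl2/pH 7 buffer (KH2PO4/Na2HPO4), 0 °C
Reagents that add atoms: none
Why: Oxidative cleavage of the 4-methoxybenzyl ether by hydride abstraction and hydrolysis of the oxocarbenium ion; the silyl ether and the unconjugated alkenes are not affected, and the limited amount of oxidant at 0 °C guards against oxidation of the new allylic alcohol.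

Step 15
Reactants: 19 (2E,6E)-3-[(tert-butyldiphenylsilyloxy)methyl]-7-methyl-9-(2,6,6-trimethylcyclohex-1-en-1-yl)nona-2,6-dien-1-ol
Product: 20 (2E,6E)-1-bromo-3-[(tert-butyldiphenylsilyloxy)methyl]-7-methyl-9-(2,6,6-trimethylcyclohex-1-en-1-yl)nona-2,6-diene
Conditions: CBr4, PPh3, CH2Cl2, –20 to 0 °C, used at once
Reagents that add atoms: carbon tetrabromide, BrC(Br)(Br)Br
Why: Appel bromination of a primary γ,γ-disubstituted allylic alcohol, which at low temperature should give the primary bromide without transposition to C7 and thus without loss of the 6E geometry.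

Step 16
Reactants: 1 2,2-dimethyl-1,3-dioxan-5-one; 21 (R)-1-amino-2-(methoxymethyl)pyrrolidine (RAMP)
Product: 22 (2R)-N-(2,2-dimethyl-1,3-dioxan-5-ylidene)-2-(methoxymethyl)pyrrolidin-1-amine
Conditions: benzene, reflux, Dean–Stark trap
Reagents that add atoms: none
Why: Condensation of a ketone with a 1,1-disubstituted hydrazine with azeotropic removal of water gives the chiral hydrazone of the dihydroxyacetone equivalent.

Step 17
Reactants: 22 (2R)-N-(2,2-dimethyl-1,3-dioxan-5-ylidene)-2-(methoxymethyl)pyrrolidin-1-amine; 20 (2E,6E)-1-bromo-3-[(tert-butyldiphenylsilyloxy)methyl]-7-methyl-9-(2,6,6-trimethylcyclohex-1-en-1-yl)nona-2,6-diene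
Product: 23 (2R)-N-[(4R)-4-{(2E,6E)-3-[(tert-butyldiphenylsilyloxy)methyl]-7-methyl-9-(2,6,6-trimethylcyclohex-1-en-1-yl)nona-2,6-dien-1-yl}-2,2-dimethyl-1,3-dioxan-5-ylidene]-2-(methoxymethyl)pyrrolidin-1-amine
Conditions: 22 (1.2 equiv), t-BuLi, THF, –78 °C; then 20, –100 °C, slowly to rt
Reagents that add atoms: none
Why: Enders RAMP-hydrazone alkylation: the lithium azaenolate is held rigid by chelation of lithium to the methoxymethyl arm, one face is shielded by the pyrrolidine, and the primary allylic bromide enters from the other face, which with the R auxiliary and this dioxanone corresponds to the 4R product. C4–C5 forms by direct displacement at C5, the fully substituted C7 disfavours transposition, and the auxiliary still attached allows the major diastereomer to be purified.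

Step 18
Reactants: 23 the alkylated RAMP hydrazone
Product: 24 (4R)-4-{(2E,6E)-3-[(tert-butyldiphenylsilyloxy)methyl]-7-methyl-9-(2,6,6-trimethylcyclohex-1-en-1-yl)nona-2,6-dien-1-yl}-2,2-dimethyl-1,3-dioxan-5-one
Conditions: sat. aq. oxalic acid, Et2O, rt
Reagents that add atoms: water, O
Why: Mild biphasic acid hydrolysis of the hydrazone, the non-oxidative cleavage used for dioxanone hydrazones; it spares the alkenes (ozone would not), the acetonide and the silyl ether, and should not epimerise the α-centre; the auxiliary is recovered from the aqueous phase.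

Step 19
Reactants: 24 the (4R)-4-substituted 2,2-dimethyl-1,3-dioxan-5-one
Product: 25 (3R,5E,9E)-6-[(tert-butyldiphenylsilyloxy)methyl]-1,3-dihydroxy-10-methyl-12-(2,6,6-trimethylcyclohex-1-en-1-yl)dodeca-5,9-dien-2-one
Conditions: 1 M aq. HCl, THF, 0 °C to rt
Reagents that add atoms: none
Why: Acid hydrolysis of the isopropylidene acetal frees the C4 and C25 hydroxyls; dilute acid at or below rt should leave the primary tert-butyldiphenylsilyl ether and the trisubstituted alkenes untouched and is kept short to avoid ketol isomerisation.

Step 20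
Reactants: 25 the (3R)-1,3-dihydroxy-2-ketone
Product: 26 (3R,5E,9E)-1-(tert-butyldimethylsilyloxy)-6-[(tert-butyldiphenylsilyloxy)methyl]-3-hydroxy-10-methyl-12-(2,6,6-trimethylcyclohex-1-en-1-yl)dodeca-5,9-dien-2-one
Conditions: t-BuMe2SiCl (1.05 equiv), imidazole, CH2Cl2, –20 to 0 °C
Reagents that add atoms: tert-butyldimethylsilyl chloride, CC(C)(C)[Si](C)(C)Cl
Why: Kinetic silylation of the primary C25 hydroxyl in preference to the hindered secondary C4 hydroxyl; this leaves O4 as the only hydroxyl able to enter the lactone in step 21.

Step 21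
Reactants: 26 the (3R)-3-hydroxy-2-ketone with O25 silylated
Product: 28 (5R)-4-[(tert-butyldimethylsilyloxy)methyl]-5-{(2E,6E)-3-[(tert-butyldiphenylsilyloxy)methyl]-7-methyl-9-(2,6,6-trimethylcyclohex-1-en-1-yl)nona-2,6-dien-1-yl}furan-2(5H)-one, via ester ylide 27 (not isolated)
Conditions: Ph3P=C=C=O (1.2 equiv), toluene, 90 °C
Reagents that add atoms: ketenylidenetriphenylphosphorane, O=C=C=P(c1ccccc1)(c1ccccc1)c1ccccc1
Why: Cascade of hydroxyl addition to the ketene ylide and intramolecular Wittig olefination, the known conversion of α-hydroxy ketones into butenolides: the C4 hydroxyl adds to give ester ylide 27, which condenses with the C3 ketone to close the five-membered lactone (O–C1 and C2=C3 formed, Ph3PO lost). The medium is neutral, so the C4 centre should be carried through unchanged.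

Step 22
Reactants: 28 the bis-silylated butenolide
Product: 29 (6E)-neomanoalide, (5R)-4-(hydroxymethyl)-5-[(2E,6E)-3-(hydroxymethyl)-7-methyl-9-(2,6,6-trimethylcyclohex-1-en-1-yl)nona-2,6-dien-1-yl]furan-2(5H)-one
Conditions: HF·pyridine, pyridine, THF, 0 °C to rt
Reagents that add atoms: none
Why: Acidic fluoride cleaves both silyl ethers; buffered HF·pyridine is used instead of a basic fluoride source because the C4 hydrogen of the butenolide is base-labile, and the alkenes and allylic alcohols tolerate it.

## Compound list

1 | 2,2-dimethyl-1,3-dioxan-5-one | CC1(C)OCC(=O)CO1 | starting material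
2 | triethyl phosphonoacetate | CCOC(=O)CP(=O)(OCC)OCC | starting material
3 | ethyl 2-(2,2-dimethyl-1,3-dioxan-5-ylidene)acetate | CCOC(=O)C=C1COC(C)(C)OC1 | intermediate
4 | 2-(2,2-dimethyl-1,3-dioxan-5-ylidene)ethanol | OCC=C1COC(C)(C)OC1 | intermediate
5 | 5-[2-(4-methoxybenzyloxy)ethylidene]-2,2-dimethyl-1,3-dioxane | COc1ccc(COCC=C2COC(C)(C)OC2)cc1 | intermediate
6 | 2-[2-(4-methoxybenzyloxy)ethylidene]propane-1,3-diol | COc1ccc(COCC=C(CO)CO)cc1 | intermediate
7 | vinyl acetate | CC(=O)OC=C | starting material
8 | (2E)-2-(hydroxymethyl)-4-(4-methoxybenzyloxy)but-2-en-1-yl acetate (acetate trans to C5) | COc1ccc(COC/C=C(/COC(C)=O)CO)cc1 | intermediate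
9 | (2Z)-2-(bromomethyl)-4-(4-methoxybenzyloxy)but-2-en-1-yl acetate (bromomethyl cis to C5) | COc1ccc(COC/C=C(/COC(C)=O)CBr)cc1 | intermediate
10 | dihydro-β-ionone, 4-(2,6,6-trimethylcyclohex-1-en-1-yl)butan-2-one | CC(=O)CCC1=C(C)CCCC1(C)C | starting material
11 | ethyl (2E)-3-methyl-5-(2,6,6-trimethylcyclohex-1-en-1-yl)pent-2-enoate | CCOC(=O)/C=C(\C)CCC1=C(C)CCCC1(C)C | intermediate
12 | (2E)-3-methyl-5-(2,6,6-trimethylcyclohex-1-en-1-yl)pent-2-en-1-ol | OC/C=C(\C)CCC1=C(C)CCCC1(C)C | intermediate
13 | 2-[(3E)-5-bromo-3-methylpent-3-en-1-yl]-1,3,3-trimethylcyclohex-1-ene | BrC/C=C(\C)CCC1=C(C)CCCC1(C)C | intermediate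
14 | {[(2E)-3-methyl-5-(2,6,6-trimethylcyclohex-1-en-1-yl)pent-2-en-1-yl]sulfonyl}benzene | O=S(=O)(C/C=C(\C)CCC1=C(C)CCCC1(C)C)c1ccccc1 | intermediate
15 | (2E,5E)-2-[2-(4-methoxybenzyloxy)ethylidene]-6-methyl-4-(phenylsulfonyl)-8-(2,6,6-trimethylcyclohex-1-en-1-yl)oct-5-en-1-yl acetate, racemic at the sulfonyl carbon | CC1=C(CC/C(C)=C/C(C/C(=C\COCc2ccc(OC)cc2)COC(C)=O)S(=O)(=O)c3ccccc3)C(C)(C)CCC1 | intermediate
16 | (2E,5E)-2-[2-(4-methoxybenzyloxy)ethylidene]-6-methyl-4-(phenylsulfonyl)-8-(2,6,6-trimethylcyclohex-1-en-1-yl)oct-5-en-1-ol, racemic at the sulfonyl carbon, formed as its lithium alkoxide | CC1=C(CC/C(C)=C/C(C/C(=C\COCc2ccc(OC)cc2)CO)S(=O)(=O)c3ccccc3)C(C)(C)CCC1 | intermediate (not isolated)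
17 | (2E,5E)-2-[2-(4-methoxybenzyloxy)ethylidene]-6-methyl-8-(2,6,6-trimethylcyclohex-1-en-1-yl)oct-5-en-1-ol (6E,10E; C24 hydroxyl free) | CC1=C(CC/C(C)=C/CC/C(=C\COCc2ccc(OC)cc2)CO)C(C)(C)CCC1 | intermediate
18 | tert-butyldiphenylsilyl ether of 17 at O24 | CC1=C(CC/C(C)=C/CC/C(=C\COCc2ccc(OC)cc2)CO[Si](c3ccccc3)(c4ccccc4)C(C)(C)C)C(C)(C)CCC1 | intermediate
19 | (2E,6E)-3-[(tert-butyldiphenylsilyloxy)methyl]-7-methyl-9-(2,6,6-trimethylcyclohex-1-en-1-yl)nona-2,6-dien-1-ol | CC1=C(CC/C(C)=C/CC/C(=C\CO)CO[Si](c3ccccc3)(c4ccccc4)C(C)(C)C)C(C)(C)CCC1 | intermediate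
20 | (2E,6E)-1-bromo-3-[(tert-butyldiphenylsilyloxy)methyl]-7-methyl-9-(2,6,6-trimethylcyclohex-1-en-1-yl)nona-2,6-diene | CC1=C(CC/C(C)=C/CC/C(=C\CBr)CO[Si](c3ccccc3)(c4ccccc4)C(C)(C)C)C(C)(C)CCC1 | intermediate
21 | (R)-1-amino-2-(methoxymethyl)pyrrolidine (RAMP) | COC[C@H]1CCCN1N | starting material
22 | (2R)-N-(2,2-dimethyl-1,3-dioxan-5-ylidene)-2-(methoxymethyl)pyrrolidin-1-amine | COC[C@H]1CCCN1N=C1COC(C)(C)OC1 | intermediate
23 | RAMP hydrazone of (4R)-4-{(2E,6E)-3-[(tert-butyldiphenylsilyloxy)methyl]-7-methyl-9-(2,6,6-trimethylcyclohex-1-en-1-yl)nona-2,6-dien-1-yl}-2,2-dimethyl-1,3-dioxan-5-one | CC1=C(CC/C(C)=C/CC/C(=C\C[C@H]2OC(C)(C)OCC2=NN3CCC[C@@H]3COC)CO[Si](c4ccccc4)(c5ccccc5)C(C)(C)C)C(C)(C)CCC1 | intermediate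
24 | (4R)-4-{(2E,6E)-3-[(tert-butyldiphenylsilyloxy)methyl]-7-methyl-9-(2,6,6-trimethylcyclohex-1-en-1-yl)nona-2,6-dien-1-yl}-2,2-dimethyl-1,3-dioxan-5-one | CC1=C(CC/C(C)=C/CC/C(=C\C[C@H]2OC(C)(C)OCC2=O)CO[Si](c3ccccc3)(c4ccccc4)C(C)(C)C)C(C)(C)CCC1 | intermediate
25 | (3R,5E,9E)-6-[(tert-butyldiphenylsilyloxy)methyl]-1,3-dihydroxy-10-methyl-12-(2,6,6-trimethylcyclohex-1-en-1-yl)dodeca-5,9-dien-2-one | CC1=C(CC/C(C)=C/CC/C(=C\C[C@@H](O)C(=O)CO)CO[Si](c2ccccc2)(c3ccccc3)C(C)(C)C)C(C)(C)CCC1 | intermediate
26 | (3R,5E,9E)-1-(tert-butyldimethylsilyloxy)-6-[(tert-butyldiphenylsilyloxy)methyl]-3-hydroxy-10-methyl-12-(2,6,6-trimethylcyclohex-1-en-1-yl)dodeca-5,9-dien-2-one | CC1=C(CC/C(C)=C/CC/C(=C\C[C@@H](O)C(=O)CO[Si](C)(C)C(C)(C)C)CO[Si](c2ccccc2)(c3ccccc3)C(C)(C)C)C(C)(C)CCC1 | intermediate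
27 | (triphenylphosphoranylidene)acetate ester of 26 at O4 (ester ylide, 4R) | CC1=C(CC/C(C)=C/CC/C(=C\C[C@@H](OC(=O)C=P(c2ccccc2)(c3ccccc3)c4ccccc4)C(=O)CO[Si](C)(C)C(C)(C)C)CO[Si](c5ccccc5)(c6ccccc6)C(C)(C)C)C(C)(C)CCC1 | intermediate (not isolated)
28 | (5R)-4-[(tert-butyldimethylsilyloxy)methyl]-5-{(2E,6E)-3-[(tert-butyldiphenylsilyloxy)methyl]-7-methyl-9-(2,6,6-trimethylcyclohex-1-en-1-yl)nona-2,6-dien-1-yl}furan-2(5H)-one | CC1=C(CC/C(C)=C/CC/C(=C\C[C@H]2OC(=O)C=C2CO[Si](C)(C)C(C)(C)C)CO[Si](c3ccccc3)(c4ccccc4)C(C)(C)C)C(C)(C)CCC1 | intermediate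
29 | (6E)-neomanoalide, (5R)-4-(hydroxymethyl)-5-[(2E,6E)-3-(hydroxymethyl)-7-methyl-9-(2,6,6-trimethylcyclohex-1-en-1-yl)nona-2,6-dien-1-yl]furan-2(5H)-one | CC1=C(CC/C(C)=C/CC/C(=C\C[C@H]2OC(=O)C=C2CO)CO)C(C)(C)CCC1 | target

## Step count and weak points

Total: 22 steps. Longest linear sequence: 17 steps (steps 1–6, 11–15 and 17–22). The sulfone branch (steps 7–10) and the hydrazone (step 16) are side branches.

**Step 5 (key step).**
- **What may go wrong:** The enzyme may discriminate the two arms incompletely, or acylation may run on to the diacetate. Acetyl migration between the two arms of 8 on standing or on silica would also erase the differentiation, which is why 8 is brominated without delay.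
- **Fallback:** This uses the enzyme in the hydrolytic direction and sets out from 6. Acetylation of both arms (Ac2O, pyridine) gives 2-[2-(4-methoxybenzyloxy)ethylidene]propane-1,3-diyl diacetate F1. The same lipase in aqueous buffer should hydrolyse only the arm it accepts (trans to C5), giving the complementary monoacetate (2Z)-2-(hydroxymethyl)-4-(4-methoxybenzyloxy)but-2-en-1-yl acetate F2 with the free hydroxyl on the future C24 arm.
- **Rejoining the route:** Silylation of F2 (t-BuPh2SiCl, imidazole) gives the silyl ether acetate F3. Methanolysis (K2CO3, MeOH) gives (2E)-2-[(tert-butyldiphenylsilyloxy)methyl]-4-(4-methoxybenzyloxy)but-2-en-1-ol F4. Appel bromination gives tert-butyl{[(2Z)-2-(bromomethyl)-4-(4-methoxybenzyloxy)but-2-en-1-yl]oxy}diphenylsilane F5. Alkylation of lithiated 14 with F5 gives the silyl ether sulfone F6, and desulfonylation with LiBHEt3 and PdCl2(dppp) returns to the route at 18.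
- **If the sense is reversed:** Should the acylation sense be opposite to that assumed, the same hydrolysis of F1 would give 8 itself.

**Step 17.**
- **What may go wrong:** The alkylation may be incomplete or lose facial selectivity, because a γ,γ-disubstituted allylic bromide that is both valuable and prone to ionisation must react with the azaenolate at very low temperature.
- **Fallback:** This keeps the C4–C5 disconnection but changes the chiral nucleophile, and sets out from 20. (S)-4-Benzyl-3-[(4-methoxybenzyloxy)acetyl]oxazolidin-2-one F7 is made by N-acylation of (S)-4-benzyloxazolidin-2-one with (4-methoxybenzyloxy)acetyl chloride. Its chelated sodium enolate (NaN(SiMe3)2, THF, –78 °C) is alkylated by 20 on the face away from the benzyl group, giving the (R)-configured α-alkoxy imide F8.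
- **Rejoining the route:** Transamidation of F8 (MeONHMe·HCl, AlMe3) gives the Weinreb amide F9. Addition of (4-methoxybenzyloxy)methyllithium, from the tributylstannane and n-BuLi, gives the bis(4-methoxybenzyl) ketone F10. DDQ removes both benzylic ethers and returns to the route at 25.

**Step 21.**
- **What may go wrong:** The C4 centre may epimerise through enolisation of the α-hydroxy ketone at 90 °C. Silyl migration from O25 to O4 would close the ring through the wrong oxygen. The intramolecular Wittig step on the hindered ketone may be slow.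
- **Fallback:** This separates acylation from olefination and sets out from 26. Esterification of the C4 hydroxyl with diethylphosphonoacetic acid (carbodiimide, catalytic DMAP, 0 °C) gives the phosphonoacetate F11. An intramolecular Horner–Wadsworth–Emmons reaction under mild base (LiCl, i-Pr2NEt, MeCN, rt) closes the butenolide and returns at 28.

**Step 12.**
- **What may go wrong:** If acetate reduction is incomplete when the catalyst is added, palladium can ionise the allylic acetate and the C24 oxygen is lost. Hydride delivery to the wrong allyl terminus would move C10=C11.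
- **Fallback:** This separates the two events so that palladium never meets an allylic acetate, and sets out from 15. Base-mediated methanolysis (K2CO3, MeOH) gives 16 as an isolated compound. Reductive desulfonylation of 16 (PdCl2(dppp), LiBHEt3) then gives 17, where the route resumes. No new compound is made.

**Step 7.**
- **What may go wrong:** E selectivity in the olefination of the methyl ketone may be incomplete, and the geometric isomers of 11 may be hard to separate.
- **Fallback:** This builds the alkene by syn-carbometalation and sets out from 10. Kinetic enolisation on the methyl side (LDA, –78 °C) and trapping with ClP(O)(OEt)2 gives the enol phosphate F12. Further LDA eliminates it to the terminal alkyne 2-(but-3-yn-1-yl)-1,3,3-trimethylcyclohex-1-ene F13. Zirconium-catalysed carboalumination (Me3Al, Cp2ZrCl2 cat., CH2Cl2) adds methyl and aluminium to the same side. The alkenylalane, activated with n-BuLi, is trapped with paraformaldehyde to give the E alcohol only, returning at 12.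

## Further compounds

F1 | step 5 | 2-[2-(4-methoxybenzyloxy)ethylidene]propane-1,3-diyl diacetate | COc1ccc(COCC=C(COC(C)=O)COC(C)=O)cc1
F2 | step 5 | (2Z)-2-(hydroxymethyl)-4-(4-methoxybenzyloxy)but-2-en-1-yl acetate (acetate cis to C5, hydroxyl trans) | COc1ccc(COC/C=C(/CO)COC(C)=O)cc1
F3 | step 5 | (2E)-2-[(tert-butyldiphenylsilyloxy)methyl]-4-(4-methoxybenzyloxy)but-2-en-1-yl acetate (silyl ether trans to C5) | COc1ccc(COC/C=C(/CO[Si](c2ccccc2)(c3ccccc3)C(C)(C)C)COC(C)=O)cc1
F4 | step 5 | (2E)-2-[(tert-butyldiphenylsilyloxy)methyl]-4-(4-methoxybenzyloxy)but-2-en-1-ol | COc1ccc(COC/C=C(/CO[Si](c2ccccc2)(c3ccccc3)C(C)(C)C)CO)cc1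
F5 | step 5 | tert-butyl{[(2Z)-2-(bromomethyl)-4-(4-methoxybenzyloxy)but-2-en-1-yl]oxy}diphenylsilane | COc1ccc(COC/C=C(/CO[Si](c2ccccc2)(c3ccccc3)C(C)(C)C)CBr)cc1
F6 | step 5 | tert-butyl{[(2E,5E)-2-[2-(4-methoxybenzyloxy)ethylidene]-6-methyl-4-(phenylsulfonyl)-8-(2,6,6-trimethylcyclohex-1-en-1-yl)oct-5-en-1-yl]oxy}diphenylsilane, racemic at the sulfonyl carbon | CC1=C(CC/C(C)=C/C(C/C(=C\COCc2ccc(OC)cc2)CO[Si](c3ccccc3)(c4ccccc4)C(C)(C)C)S(=O)(=O)c5ccccc5)C(C)(C)CCC1
F7 | step 17 | (S)-4-benzyl-3-[(4-methoxybenzyloxy)acetyl]oxazolidin-2-one | COc1ccc(COCC(=O)N2[C@@H](Cc3ccccc3)COC2=O)cc1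
F8 | step 17 | (S)-4-benzyl-3-[(2R,4E,8E)-5-[(tert-butyldiphenylsilyloxy)methyl]-2-(4-methoxybenzyloxy)-9-methyl-11-(2,6,6-trimethylcyclohex-1-en-1-yl)undeca-4,8-dienoyl]oxazolidin-2-one | CC1=C(CC/C(C)=C/CC/C(=C\C[C@@H](OCc2ccc(OC)cc2)C(=O)N2[C@@H](Cc3ccccc3)COC2=O)CO[Si](c4ccccc4)(c5ccccc5)C(C)(C)C)C(C)(C)CCC1
F9 | step 17 | (2R,4E,8E)-5-[(tert-butyldiphenylsilyloxy)methyl]-N-methoxy-2-(4-methoxybenzyloxy)-N,9-dimethyl-11-(2,6,6-trimethylcyclohex-1-en-1-yl)undeca-4,8-dienamide | CC1=C(CC/C(C)=C/CC/C(=C\C[C@@H](OCc2ccc(OC)cc2)C(=O)N(C)OC)CO[Si](c3ccccc3)(c4ccccc4)C(C)(C)C)C(C)(C)CCC1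
F10 | step 17 | (3R,5E,9E)-6-[(tert-butyldiphenylsilyloxy)methyl]-1,3-bis(4-methoxybenzyloxy)-10-methyl-12-(2,6,6-trimethylcyclohex-1-en-1-yl)dodeca-5,9-dien-2-one | CC1=C(CC/C(C)=C/CC/C(=C\C[C@@H](OCc2ccc(OC)cc2)C(=O)COCc2ccc(OC)cc2)CO[Si](c3ccccc3)(c4ccccc4)C(C)(C)C)C(C)(C)CCC1
F11 | step 21 | (diethoxyphosphoryl)acetate ester of 26 at O4 (4R) | CC1=C(CC/C(C)=C/CC/C(=C\C[C@@H](OC(=O)CP(=O)(OCC)OCC)C(=O)CO[Si](C)(C)C(C)(C)C)CO[Si](c2ccccc2)(c3ccccc3)C(C)(C)C)C(C)(C)CCC1
F0 | step 12 | none | none
F12 | step 7 | diethyl 4-(2,6,6-trimethylcyclohex-1-en-1-yl)but-1-en-2-yl phosphate | C=C(CCC1=C(C)CCCC1(C)C)OP(=O)(OCC)OCC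
F13 | step 7 | 2-(but-3-yn-1-yl)-1,3,3-trimethylcyclohex-1-ene | C#CCCC1=C(C)CCCC1(C)C
A1 | alternative 1 | RAMP hydrazone of the (4R)-4-alkylated dioxanone carrying C5–C19 with a tert-butyldimethylsilyl ether at O24 | COC[C@H]1CCCN1N=C2COC(C)(C)O[C@@H]2C/C=C(/CO[Si](C)(C)C(C)(C)C)CC/C=C(\C)CCC3=C(C)CCCC3(C)C
A2 | alternative 1 | (2E,6E)-1-bromo-3-[(tert-butyldimethylsilyloxy)methyl]-7-methyl-9-(2,6,6-trimethylcyclohex-1-en-1-yl)nona-2,6-diene | BrC/C=C(/CO[Si](C)(C)C(C)(C)C)CC/C=C(\C)CCC1=C(C)CCCC1(C)C
A3 | alternative 2 | (R,6E)-homoallylic alcohol with C24 attached as an (isopropoxydimethylsilyl)methyl group and a 4-methoxybenzyl ether on the C3 oxygen | COc1ccc(COC[C@H](O)C/C=C(/C[Si](C)(C)OC(C)C)CC/C=C(\C)CCC2=C(C)CCCC2(C)C)cc1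
A4 | alternative 2 | (R)-homopropargylic alcohol, (2R,8E)-1-(4-methoxybenzyloxy)-9-methyl-11-(2,6,6-trimethylcyclohex-1-en-1-yl)undec-8-en-4-yn-2-ol | COc1ccc(COC[C@H](O)CC#CCC/C=C(\C)CCC2=C(C)CCCC2(C)C)cc1
A5 | alternative 2 | (isopropoxydimethylsilyl)methylmagnesium chloride | CC(C)O[Si](C)(C)C[Mg]Cl
A6 | alternative 3 | (6E)-neomanoalide bis(tert-butyldimethylsilyl) ether, 4R | CC1=C(CC/C(C)=C/CC/C(=C\C[C@H]2OC(=O)C=C2CO[Si](C)(C)C(C)(C)C)CO[Si](C)(C)C(C)(C)C)C(C)(C)CCC1
A7 | alternative 3 | achiral 4-[(tert-butyldimethylsilyloxy)methyl]-5-substituted furan-2(3H)-one carrying the C5–C19 chain with O24 silylated | CC1=C(CC/C(C)=C/CC/C(=C\CC2=C(CO[Si](C)(C)C(C)(C)C)CC(=O)O2)CO[Si](C)(C)C(C)(C)C)C(C)(C)CCC1
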